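You want the part of the electrophile that has reacted by 25 h in south, west and east, which step free base from 0.800 equiv through 1.60 equiv to 3.20 equiv.

| flask | electrophile | free base | gas | remark | time |
|---|---|---|---|---|---|
| birch | 0.30 M | 0.80 equiv (fed, over 20 h) | 33 mM (held) | run made earlier; the fed solution adds 0.50 times the starting volume |  |
| south | 0.20 M | 0.800 equiv (fed, over 20 h) | 33 mM (held) | the fed solution adds 0.50 times the starting volume | 25 h |
| west | 0.20 M | 1.60 equiv (fed, over 20 h) | 33 mM (held) | the fed solution adds 0.50 times the starting volume | 25 h |
| east | 0.20 M | 3.20 equiv (fed, over 20 h) | 33 mM (held) | the fed solution adds 0.50 times the starting volume | 25 h |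

- birch (time / h: electrophile / %, product / %): 0.667: 99.6, 0; 1.33: 99.1, 0.9; 2.00: 97.9, 1.9; 3.00: 97.4, 2.5; 4.00: 95.8, 3.4; 5.00: 94.9, 4.5

(scatter of a reading: 0.3 percentage points)

- charges are per starting volume, the dose included; the dosed solution carries all of it
- at the start none of the gas is in solution
- a reading or a percentage of product counts all its forms, free or not
- no earlier run changes the charge of free base; that part of a forecast is a guess

- part of the electrophile that has reacted at the end, south
- part of the electrophile that has reacted at the end, west
- part of the electrophile that has reacted at the end, east
- what raising the equivalents of free base from its lowest to its highest value here does to the part of the electrophile that has reacted (changes below 5 percentage points count as none) (no change / it rises / it falls)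

Start from the short end. Gas is held at 33 mM, so take the electrophile loss as pseudo-first-order. Call k′ the pseudo-first-order constant, minus the logarithm of the fraction of electrophile left divided by the time. The last birch reading gives 0.0105 h⁻¹, a reading that carries the scatter of 0.3 percentage points.

For small times the part reacted, X, is about k′t, and at 25 h that straight line says 26.2%. At the long end the electrophile left tends to nothing, so the line must bend. Joining both ends gives X = 1 − exp(−k′t), which is 23.0% at 25 h, less than the line. If the loss is first order in electrophile, neither the start at 0.20 M instead of 0.30 M nor the dilution by the feed, 0.50 of the starting volume, moves that fraction.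

The weak link is free base. In birch the feed had delivered 10.0% of its charge by 2.00 h and 25.0% by 5.00 h. Yet the product reading stood at 1.9% by 2.00 h and gained 2 points in the equally long stretch from 3.00 h to 5.00 h, about the same. So I commit to 23.0% in south, west and east, with no change. Since no run varied the charge of free base, that part stays a guess.

The forecast gives 22% (13% to 27%) for south, 23.5% (17% to 38%) for west, 24.5% (18% to 55%) for east, and no change: “Base charge then matters little”. Where I hold one figure, it lets the figure creep upward with base.

    acid set free + free base ⇌ salt of the base (K = 14000 M⁻¹, k = 0.00625 M⁻¹ min⁻¹)
    gas ⇌ nucleophile, rate k2*(csat - [nucleophile]) (kL = 0.0988 min⁻¹)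
    crystals ⇌ product, rate k3*(cs3 - [product]) while solid is left; crystals form when [product] > cs3 (solubility = 24.0 mM, k = 0.0130 min⁻¹)
    electrophile + nucleophile → acid set free + product (k = 0.00509 M⁻¹ min⁻¹)
    nucleophile + acid set free ⇌ protonated nucleophile, settled at all times (K = 21200 M⁻¹)

The flasks give 21.8% in south, 21.8% in west and 21.8% in east, so raising free base from its lowest to its highest value gives no change, a change of 0 points. In east at 7.88 h, electrophile has a half-life of 70 h by its reaction with nucleophile, while free base has 4300 d by the forward step to salt of the base, far longer. At 25 h, east still holds >99.9% of its free base and 78% of its electrophile. Carried to east left until 4.0 d, k′ gives 63.5%, and that flask stands at 61.6%.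

The readings stem from a simulated flask with constants of no real substance.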